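How long are the chains in this flask at 12 min, and how much free monomer has gone into them? I follow one molecule of initiator through its forks.

common to all: impurity 16 µM

|  | free monomer | initiator | remark | time |
|---|---|---|---|---|
| green | 0.017 M | 68 µM | run made earlier |  |
| red | 0.026 M | 68 µM | run made earlier |  |
| violet | 0.034 M | 140 µM | run made earlier |  |
| flask | 0.034 M | 68 µM |  | 12 min |

| run | time / min | monomer in chains / % | free monomer / % |
|---|---|---|---|
| green | 0.417 | 5.7 | 93.9 |
| green | 1.00 | 8.1 | 91.5 |
| green | 2.00 | 9.6 | 89.9 |
| green | 3.00 | 8.6 | 91.3 |
| green | 4.00 | 8.9 | 90.4 |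
| green | 6.00 | 8.1 | 90.0 |
| green | 8.00 | 9.1 | 90.4 |
| red | 0.500 | 9.0 | 90.6 |
| red | 0.833 | 9.7 | 89.4 |
| red | 1.33 | 8.9 | 90.6 |
| red | 2.00 | 9.4 | 90.4 |
| red | 3.00 | 9.6 | 90.7 |
| red | 5.00 | 9.7 | 89.3 |
| red | 8.00 | 10.0 | 89.8 |
| violet | 0.667 | 19.7 | 79.5 |
| violet | 2.00 | 20.6 | 81.0 |
| violet | 3.00 | 20.8 | 79.8 |
| violet | 5.00 | 19.6 | 79.8 |
| violet | 8.00 | 20.0 | 78.9 |

(scatter of a reading: 0.5 percentage points)

- average number of monomer units in a chain (chains begun, living or dead) at 12 min
- part of the free monomer that has reacted at 12 min

- the average divides the monomer in chains by the number of chains begun, living and dead together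
- the earlier runs do not show the number of chains; that part of a forecast is a guess

In the first instants the initiator meets impurity or free monomer. I assume that each impurity molecule takes one initiator, which leaves 52.0 µM of c(initiator) in this flask to begin chains. In the middle the chains grow, and the green run is still rising between 0.417 min and 2.00 min. At the end they stop: the violet run stands flat from 0.667 min, with free monomer still at 78.9 % in its last reading.

The violet run has this flask's monomer charge, and its monomer in chains averages 20.1 %. That reads as 55.2 units, and this is the chain yield, the monomer units taken up per initiator that escapes the impurity, or kinetic chain length. The green plateau reads 29.0 and the red 47.4, both lower than violet, so I carry the violet value over, although violet's initiator differs. For this flask, on its plateau, I reckon dp 55.2 and c 8.45 %.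

The forecast gives dp 55 (42 to 72) and c 9.7 % (8.6 % to 11 %), holding that “the reaction ends by losing its active species, not by running out of monomer”. Its c is higher than mine.

The flask gives dp 57.0 and c 8.87 %.

    initiator + impurity → spent initiator A (k = 9.20 × 10⁵ M⁻¹ s⁻¹)
    living end + free monomer → dead end B (k = 3.80 M⁻¹ s⁻¹)
    free monomer + initiator → living end + monomer in chains (k = 8.30 M⁻¹ s⁻¹)
    monomer in chains + living end → free monomer + living end, rate k4*[living end] as long as [monomer in chains] is above zero (k = 3.50 s⁻¹)
    free monomer + living end → monomer in chains + living end, rate k5*[living end]*[free monomer] (k = 320 M⁻¹ s⁻¹)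

In this flask the living end has a half-life against dead end B of 0.094 min at 0.156 min, short beside the 12 min asked. By 6.00 min it stands at 0 M, with free monomer at 91.1 %. The answer c moves by 4 points at c(initiator) 44.2 µM or 92.4 µM, which takes it outside the forecast's range. A neighbour flask charged with 1.7 × 10⁻⁵ M of initiator holds 1.57 × 10⁻⁵ M of spent initiator A, so 1.26 µM began chains; the chain yield then gives c 0.205 %, and that flask shows 0.232 %.

(The readings were generated by integration for an exercise, and the scatter is random.)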